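The γ-lactone (ring atoms O, C6, C7, C11, C12) is tied to the ten-membered carbocycle (C1–C10) through the C6–O bond, and C7 is a plain methylene group next to C6. Everything therefore rests on cutting C7–C11. A rhodium carbene raised at C11 of a C6-bound diazophosphonoacetate inserts into one C7–H bond. This single operation closes the lactone, sets C7 and leaves the phosphonate needed for the last methylenation. The precursor is the fully acylated macrocycle: cis-4,5-epoxide, C1=C10 enoate, C8 methacrylate, C9 acetate. It is built from a nerol-derived epoxy aldehyde and a C7–C10 methyl ketone by boron aldol and ring-closing metathesis.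

Key step: step 17

Numbering: germacrane atom labels of the target are used for all intermediates (C1=C10 enoate, C4–C5 epoxide, C14 = ester carbon on C10, C15 = methyl on C4, C11–C13 = lactone side carbons).
Assumption: C11 of the α-phosphono lactone formed in the key step is configurationally labile and becomes sp2 in the last step, so one epimer is drawn and either serves.

Step 1
Reactants: 1 nerol
Product: 2 (2S,3R)-2,3-epoxynerol
Conditions: Ti(OiPr)4 (10 mol%), L-(+)-diethyl tartrate (12 mol%), t-BuOOH (decane), 4 Å molecular sieves, CH2Cl2, −20 °C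
Reagents that add atoms: tert-butyl hydroperoxide, CC(C)(C)OO
Why: Sharpless asymmetric epoxidation: the allylic hydroxyl binds the titanium tartrate so only the C4=C5 alkene reacts, syn oxygen transfer turns the Z alkene into the cis epoxide, and L-(+)-tartrate selects the face that gives 4R,5S.

Step 2
Reactants: 2 (2S,3R)-2,3-epoxynerol
Product: 4 3-[(2R,3S)-3-(hydroxymethyl)-2-methyloxiran-2-yl]propanal, via secondary ozonide 3 (not isolated)
Conditions: O3, CH2Cl2, −78 °C; then Me2S, −78 °C → rt
Reagents that add atoms: ozone, [O-][O+]=O
Why: Ozonolysis with reductive work-up cleaves the only remaining alkene to the C1 aldehyde, while epoxide and alcohol are inert to ozone and Me2S.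

Step 3
Reactants: 4 3-[(2R,3S)-3-(hydroxymethyl)-2-methyloxiran-2-yl]propanal
Product: 5 [(2S,3R)-3-(but-3-en-1-yl)-3-methyloxiran-2-yl]methanol
Conditions: Ph3PCH3Br, KN(SiMe3)2 (2.5 equiv each), THF, −78 → 0 °C
Reagents that add atoms: methyltriphenylphosphonium bromide, C[P+](c1ccccc1)(c1ccccc1)c1ccccc1.[Br-]
Why: Wittig methylenation: excess non-stabilised ylide first takes the hydroxyl proton and then converts the unhindered aldehyde into the terminal alkene needed for metathesis, without touching a stereocentre.

Step 4
Reactants: 5 [(2S,3R)-3-(but-3-en-1-yl)-3-methyloxiran-2-yl]methanol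
Product: 6 (2R,3R)-3-(but-3-en-1-yl)-3-methyloxirane-2-carbaldehyde
Conditions: TEMPO (10 mol%), PhI(OAc)2, CH2Cl2, rt
Reagents that add atoms: none
Why: Oxoammonium (TEMPO) oxidation stops at the aldehyde under almost neutral conditions, so the epoxide survives and C5 is not epimerised.

Step 5
Reactants: 7 methyl propiolate; 8 acrolein
Product: 10 racemic methyl 3-hydroxy-2-methylidenepent-4-enoate, via vinylalane 9 (not isolated)
Conditions: 7, i-Bu2AlH, N-methylmorpholine N-oxide, THF, 0 °C; then 8, 0 °C → rt; aq. potassium sodium tartrate
Reagents that add atoms: diisobutylaluminium hydride, CC(C)C[AlH]CC(C)C (its aluminium is held only in 9 and leaves on work-up)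
Why: Vinylalumination: hydroalumination of the propiolate gives the α-metalated acrylate 9, which adds 1,2 to acrolein to give the Morita–Baylis–Hillman-type alcohol without amine-induced oligomerisation of acrolein.

Step 6
Reactants: 10 racemic methyl 3-hydroxy-2-methylidenepent-4-enoate
Product: 11 methyl (3R)-3-hydroxy-2-methylidenepent-4-enoate
Conditions: Ti(OiPr)4 (15 mol%), D-(−)-diisopropyl tartrate (18 mol%), t-BuOOH (0.6 equiv), 4 Å molecular sieves, CH2Cl2, −20 °C, run to just past half conversion
Reagents that add atoms: none
Why: Sharpless kinetic resolution: with D-(−)-tartrate the (S)-alcohol is epoxidised quickly at its vinyl group while the (R)-alcohol, which carries the future C9 configuration, is left behind, and the acrylate alkene is too electron-poor to react.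

Step 7
Reactants: 11 methyl (3R)-3-hydroxy-2-methylidenepent-4-enoate
Product: 12 methyl (3R)-2-methylidene-3-(triethylsilyloxy)pent-4-enoate
Conditions: Et3SiCl, imidazole, CH2Cl2, 0 °C
Reagents that add atoms: chlorotriethylsilane, CC[Si](Cl)(CC)CC
Why: Imidazole-promoted silylation gives a non-chelating C9 ether that survives the following steps and can later be removed under mild buffered fluoride conditions.

Step 8
Reactants: 12 methyl (3R)-2-methylidene-3-(triethylsilyloxy)pent-4-enoate
Product: 13 methyl (3S)-2-methylidene-4-oxo-3-(triethylsilyloxy)pentanoate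
Conditions: Pd(Quinox)Cl2 (5 mol%; Quinox = 2-(4,5-dihydrooxazol-2-yl)quinoline), AgSbF6 (12 mol%), aq. t-BuOOH, CH2Cl2, 0 °C → rt
Reagents that add atoms: tert-butyl hydroperoxide, CC(C)(C)OO
Why: Wacker–Tsuji oxidation with a cationic ligand-controlled palladium catalyst turns the monosubstituted alkene of a protected allylic alcohol into the methyl ketone (C7–C8), leaves the electron-poor acrylate alone and does not touch C9 (its descriptor changes to S only through the priority rules).

Step 9
Reactants: 13 methyl (3S)-2-methylidene-4-oxo-3-(triethylsilyloxy)pentanoate; 6 (2R,3R)-3-(but-3-en-1-yl)-3-methyloxirane-2-carbaldehyde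
Product: 15 methyl (3S,6S)-6-[(2S,3R)-3-(but-3-en-1-yl)-3-methyloxiran-2-yl]-6-hydroxy-2-methylidene-4-oxo-3-(triethylsilyloxy)hexanoate, via boron enolate 14 (not isolated)
Conditions: 13, Cy2BCl, Et3N, Et2O, −78 → 0 °C; then 6, −78 → −20 °C; MeOH, pH 7 buffer, H2O2, 0 °C
Reagents that add atoms: chlorodicyclohexylborane, ClB(C1CCCCC1)C1CCCCC1 (its boron is held only in 14 and leaves on work-up)
Why: Boron-mediated aldol: soft enolisation takes place on the methyl side (C7), and enolate 14 attacks the aldehyde face anti to the epoxide C–O bond (Felkin–Anh), a bias sharpened by the C4 substituent cis to the formyl group, giving the 5,6-anti (6S) carbinol while the non-chelating C9 silyl ether exerts little opposing influence.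

Step 10
Reactants: 15 aldol adduct (C6–OH, C8 ketone)
Product: 16 methyl (3S,4S,6S)-6-[(2S,3R)-3-(but-3-en-1-yl)-3-methyloxiran-2-yl]-4,6-dihydroxy-2-methylidene-3-(triethylsilyloxy)hexanoate
Conditions: Me4NBH(OAc)3, MeCN/AcOH, −30 °C
Reagents that add atoms: none
Why: Evans–Saksena reduction: the C6 hydroxyl exchanges onto boron and delivers hydride to C8 through a chair transition state, giving the 6,8-anti diol (8S), which is also the Felkin sense set by the C9 silyloxy group, and enoate and epoxide are inert to the triacetoxyborohydride.

Step 11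
Reactants: 16 anti-6,8-diol; 17 diethylphosphonoacetic acid
Product: 18 acyclic C6 diethylphosphonoacetate with free C8–OH and C9–OSiEt3
Conditions: 17 (1.05 equiv), EDC·HCl, DMAP (cat.), CH2Cl2, −20 → 0 °C
Reagents that add atoms: none
Why: Steglich-type carbodiimide esterification: with one equivalent of acid at low temperature the C6 hydroxyl, flanked by a CH2 group and the tied-back epoxide, should react ahead of the C8 hydroxyl, which is shielded by the silyloxy-bearing, branched C9.

Step 12
Reactants: 18 acyclic C6 diethylphosphonoacetate
Product: 19 ten-membered epoxy enoate (4R,5S,6S,8S,9S; 1(10)E) with C6 phosphonoacetate, free C8–OH and C9–OSiEt3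
Conditions: second-generation Hoveyda–Grubbs catalyst (15 mol%), 1,4-benzoquinone (30 mol%), toluene (1 mM), 80 °C, argon sparge
Reagents that add atoms: none
Why: Ring-closing metathesis: the catalyst loads on the terminal alkene (C1) and closes onto the 1,1-disubstituted acrylate at C10 with loss of ethene, the cis epoxide folds the chain, a ten-membered ring favours the geometry with C2 and C9 cis (the required 1(10)E enoate), and no methacrylate is yet present to compete.

Step 13
Reactants: 19 macrocyclic C8 alcohol; 20 methacrylic anhydride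
Product: 21 macrocycle with C8 methacrylate, C6 phosphonoacetate and C9–OSiEt3
Conditions: 20, DMAP, Et3N, CH2Cl2, rt
Reagents that add atoms: none
Why: DMAP-catalysed acylation of the only free hydroxyl group, under amine bases too weak to deprotonate the phosphonoacetate.

Step 14
Reactants: 21 C8 methacrylate, C9 silyl ether
Product: 22 macrocycle with free C9–OH
Conditions: HF·pyridine, pyridine, THF, 0 °C
Reagents that add atoms: none
Why: Fluoride-driven desilylation in a pyridine-buffered medium removes the labile triethylsilyl group quickly, and the non-basic conditions avoid an O8-to-O9 acyl shift and should spare the epoxide.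

Step 15
Reactants: 22 C9 alcohol
Product: 23 macrocycle with C9 acetate, C8 methacrylate and C6 phosphonoacetate
Conditions: Ac2O, pyridine, DMAP (cat.), CH2Cl2, 0 °C → rt
Reagents that add atoms: acetic anhydride, CC(=O)OC(C)=O
Why: Standard DMAP-catalysed acetylation of the single remaining hydroxyl group, with retention at C9.

Step 16
Reactants: 23 C6 phosphonoacetate
Product: 24 ten-membered epoxy enoate with C6 diazophosphonoacetate, C8 methacrylate and C9 acetate
Conditions: 4-acetamidobenzenesulfonyl azide, DBU, MeCN, 0 °C → rt
Reagents that add atoms: 4-acetamidobenzenesulfonyl azide, CC(=O)Nc1ccc(cc1)S(=O)(=O)N=[N+]=[N-]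
Why: Regitz diazo transfer: DBU deprotonates only the CH2 group activated by both P=O and C=O, the carbanion attacks the terminal azide nitrogen and the sulfonamide leaves, so the sensitive diazo group is introduced last.

Step 17
Reactants: 24 C6 diazophosphonoacetate
Product: 25 trans-fused α-diethoxyphosphoryl γ-lactone (4R,5S,6S,7R,8S,9S; one C11 epimer drawn)
Conditions: Rh2(O2CC7H15)4 (5 mol%), 4 Å molecular sieves, CH2Cl2 (5 mM), 40 °C, slow addition of 24
Reagents that add atoms: none
Why: Loss of N2 from 24 on the divalent rhodium dimer leaves a metal-bound, electron-poor carbene at C11, whose empty orbital takes up the C7–H bonding pair while C7–C11 forms in the same concerted event, so C7 keeps the geometry of the hydrogen that is replaced; this is the established dirhodium-catalysed intramolecular C–H insertion of α-diazo-α-phosphonoacetates to α-phosphono-γ-butyrolactones. The lactone ring (O, C6, C7, C11, C12) closes by 1,5-insertion, the five-membered mode that ester-tethered carbenes prefer over four-membered closure at C6–H and six-membered closure at C8–H. C7 (7R) is fixed by the choice between two diastereotopic hydrogens: only a hydrogen gauche to the C6–O bond can be reached, and where C5–C6–C7–C8 is extended that is solely the one on the ring face of H6, whose replacement gives the trans fusion, whereas C11 is labile and of no consequence. Site selectivity is built into 24: the other five-ring candidate, C5–H, is a strong s-rich oxirane bond, C8–H and C9–H sit on acyloxy-bearing carbons, no O–H or silyloxy C–H remains, and all three alkenes are conjugated to esters and so are poor partners for an electrophilic carbene. Slow addition at high dilution over sieves suppresses carbene dimerisation and capture by water, and the soluble, weakly Lewis acidic carboxylate catalyst should leave the epoxide intact.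

Step 18
Reactants: 25 α-phosphono lactone
Product: 26 target CNP0153978.8
Conditions: K2CO3, aq. HCHO (37%), THF, 0 °C → rt
Reagents that add atoms: formaldehyde, C=O
Why: Horner–Wadsworth–Emmons olefination: carbonate deprotonates C11 (both epimers converge), the carbanion adds to formaldehyde and diethyl phosphate is lost to give C11=C13, under conditions mild enough for the three esters and with the sensitive α-methylene lactone appearing only at the end.

Compound list
1 | nerol, (Z)-3,7-dimethylocta-2,6-dien-1-ol | CC(C)=CCC/C(C)=C\CO | starting material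
2 | (2S,3R)-2,3-epoxynerol | OC[C@@H]1O[C@]1(C)CCC=C(C)C | intermediate
3 | secondary ozonide of 2 (not isolated) | OC[C@@H]1O[C@]1(C)CCC1OOC(C)(C)O1 | intermediate
4 | 3-[(2R,3S)-3-(hydroxymethyl)-2-methyloxiran-2-yl]propanal | OC[C@@H]1O[C@]1(C)CCC=O | intermediate
5 | [(2S,3R)-3-(but-3-en-1-yl)-3-methyloxiran-2-yl]methanol | OC[C@@H]1O[C@]1(C)CCC=C | intermediate
6 | (2R,3R)-3-(but-3-en-1-yl)-3-methyloxirane-2-carbaldehyde | O=C[C@@H]1O[C@]1(C)CCC=C | intermediate
7 | methyl propiolate | C#CC(=O)OC | starting material
8 | acrolein | C=CC=O | starting material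
9 | [1-(methoxycarbonyl)vinyl]diisobutylaluminium (not isolated) | C=C(C(=O)OC)[Al](CC(C)C)CC(C)C | intermediate
10 | racemic methyl 3-hydroxy-2-methylidenepent-4-enoate | C=CC(O)C(=C)C(=O)OC | intermediate
11 | methyl (3R)-3-hydroxy-2-methylidenepent-4-enoate | C=C[C@@H](O)C(=C)C(=O)OC | intermediate
12 | methyl (3R)-2-methylidene-3-(triethylsilyloxy)pent-4-enoate | C=C[C@@H](O[Si](CC)(CC)CC)C(=C)C(=O)OC | intermediate
13 | methyl (3S)-2-methylidene-4-oxo-3-(triethylsilyloxy)pentanoate | CC(=O)[C@@H](O[Si](CC)(CC)CC)C(=C)C(=O)OC | intermediate
14 | dicyclohexylboron enolate of 13 (not isolated) | C=C(OB(C1CCCCC1)C1CCCCC1)[C@@H](O[Si](CC)(CC)CC)C(=C)C(=O)OC | intermediate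
15 | aldol adduct, 4R,5S,6S,9S, C6–OH, C8 ketone | C=CCC[C@@]1(C)O[C@H]1[C@@H](O)CC(=O)[C@@H](O[Si](CC)(CC)CC)C(=C)C(=O)OC | intermediate
16 | anti-6,8-diol, 4R,5S,6S,8S,9S | C=CCC[C@@]1(C)O[C@H]1[C@@H](O)C[C@H](O)[C@@H](O[Si](CC)(CC)CC)C(=C)C(=O)OC | intermediate
17 | diethylphosphonoacetic acid | CCOP(=O)(CC(=O)O)OCC | starting material
18 | acyclic C6 diethylphosphonoacetate, C8–OH, C9–OSiEt3 | C=CCC[C@@]1(C)O[C@H]1[C@@H](OC(=O)CP(=O)(OCC)OCC)C[C@H](O)[C@@H](O[Si](CC)(CC)CC)C(=C)C(=O)OC | intermediate
19 | ten-membered epoxy enoate, C6 phosphonoacetate, C8–OH, C9–OSiEt3 | O[C@H]1C[C@H](OC(=O)CP(=O)(OCC)OCC)[C@@H]2O[C@]2(C)CC/C=C(/C(=O)OC)[C@@H]1O[Si](CC)(CC)CC | intermediate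
20 | methacrylic anhydride | C=C(C)C(=O)OC(=O)C(C)=C | starting material
21 | macrocycle, C8 methacrylate, C9–OSiEt3 | C=C(C)C(=O)O[C@H]1C[C@H](OC(=O)CP(=O)(OCC)OCC)[C@@H]2O[C@]2(C)CC/C=C(/C(=O)OC)[C@@H]1O[Si](CC)(CC)CC | intermediate
22 | macrocycle, C8 methacrylate, C9–OH | C=C(C)C(=O)O[C@H]1C[C@H](OC(=O)CP(=O)(OCC)OCC)[C@@H]2O[C@]2(C)CC/C=C(/C(=O)OC)[C@@H]1O | intermediate
23 | macrocycle, C8 methacrylate, C9 acetate, C6 phosphonoacetate | C=C(C)C(=O)O[C@H]1C[C@H](OC(=O)CP(=O)(OCC)OCC)[C@@H]2O[C@]2(C)CC/C=C(/C(=O)OC)[C@@H]1OC(C)=O | intermediate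
24 | key-step precursor, C6 diazophosphonoacetate | C=C(C)C(=O)O[C@H]1C[C@H](OC(=O)C(=[N+]=[N-])P(=O)(OCC)OCC)[C@@H]2O[C@]2(C)CC/C=C(/C(=O)OC)[C@@H]1OC(C)=O | intermediate
25 | key-step product, trans-fused α-phosphono lactone | C=C(C)C(=O)O[C@H]1[C@H]2[C@@H](P(=O)(OCC)OCC)C(=O)O[C@@H]2[C@@H]2O[C@]2(C)CC/C=C(/C(=O)OC)[C@@H]1OC(C)=O | intermediate
26 | CNP0153978.8, 4R,5S,6S,7R,8S,9S, 1(10)E | C=C(C)C(=O)O[C@H]1[C@H]2C(=C)C(=O)O[C@@H]2[C@@H]2O[C@]2(C)CC/C=C(/C(=O)OC)[C@@H]1OC(C)=O | target

Total step count: 18. Longest linear sequence: 14 (steps 1–4 and 9–18, from nerol).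

Steps most likely to fail

Step 17. The carbene may be diverted before it reaches C7–H. It could be captured by the epoxide oxygen as an oxonium ylide, or it could insert at C5–H or C6–H. It may also take the C7 hydrogen that leads to cis fusion. All of these outcomes depend on the conformer population of the fully acylated ring. The fallback changes the ring that meets the carbene and the order of events, not the catalyst: the lactone is made before C9 is deprotected, so the bulky silyloxy group imposes a different ring shape. It sets out from 21. Diazo transfer gives the C9-silylated diazophosphonoacetate F1. Dirhodium-catalysed insertion gives the C9-silylated α-phosphono lactone F2. Buffered HF·pyridine gives the C9-hydroxy α-phosphono lactone F3. Acetylation with Ac2O, pyridine and DMAP brings the route back at 25.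

Step 12. Cross-metathesis of the terminal alkene (oligomerisation) may outrun closure onto the hindered acrylate, or the terminal alkene may migrate before closure. The fallback closes the ring on a differently shaped chain, two steps earlier. It sets out from 15, where C8 is sp2 and the C6–OH to C8=O hydrogen bond folds the C6–C8 segment. Ring-closing metathesis gives the macrocyclic β-hydroxy ketone F4. Evans–Saksena reduction within the ring gives the macrocyclic anti-6,8-diol F5. Carbodiimide coupling of the C6 hydroxyl with 17 brings the route back at 19.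

Step 11. Discrimination between the two secondary hydroxyl groups may be poor, giving the C8 ester, double acylation or a 1,3-acyl shift. The fallback lets the mechanism choose the oxygen instead of sterics. It sets out from 15, which undergoes an Evans–Tishchenko reduction with diethyl (2-oxoethyl)phosphonate and catalytic SmI2 in THF at −10 °C. The C6 hemiacetal delivers hydride to the C8 ketone intramolecularly, giving the 6,8-anti relationship, and is itself oxidised to the C6 phosphonoacetate. This gives 18 directly and replaces steps 10 and 11; no new compound is made.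

Further compounds
F1 | step 17 | C9-silylated diazophosphonoacetate macrocycle | C=C(C)C(=O)O[C@H]1C[C@H](OC(=O)C(=[N+]=[N-])P(=O)(OCC)OCC)[C@@H]2O[C@]2(C)CC/C=C(/C(=O)OC)[C@@H]1O[Si](CC)(CC)CC
F2 | step 17 | C9-silylated α-phosphono lactone | C=C(C)C(=O)O[C@H]1[C@H]2[C@@H](P(=O)(OCC)OCC)C(=O)O[C@@H]2[C@@H]2O[C@]2(C)CC/C=C(/C(=O)OC)[C@@H]1O[Si](CC)(CC)CC
F3 | step 17 | C9-hydroxy α-phosphono lactone | C=C(C)C(=O)O[C@H]1[C@H]2[C@@H](P(=O)(OCC)OCC)C(=O)O[C@@H]2[C@@H]2O[C@]2(C)CC/C=C(/C(=O)OC)[C@@H]1O
F4 | step 12 | macrocyclic β-hydroxy ketone | O=C1C[C@H](O)[C@@H]2O[C@]2(C)CC/C=C(/C(=O)OC)[C@@H]1O[Si](CC)(CC)CC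
F5 | step 12 | macrocyclic anti-6,8-diol | O[C@H]1C[C@H](O)[C@@H]2O[C@]2(C)CC/C=C(/C(=O)OC)[C@@H]1O[Si](CC)(CC)CC
F0 | step 11 | none | none
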